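**Retrosynthetic overview**
- The target is (2S)-naringenin joined to apigenin through C8–C8''. The only disconnection is this biaryl bond, and both carbons are innately nucleophilic phloroglucinol CH positions.
- The polarity of the flavone C8 is inverted: C8–H → C8–I → C8–SnBu3 → C8–Pb(OAc)3, an aryl cation equivalent. Ligand coupling on lead then delivers it from O7 to C8 of a 7-hydroxyflavanone.
- The flavanone partner is (2S)-naringenin 4',5-diacetate. Capping O5 steers the transfer to C8, capping O4' protects C2, and the stereocentre comes from the chiral pool and is never touched.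
- No ring is formed: rings A, C and B of both halves arrive intact. Order: flavone arm (3 steps) and flavanone arm (2 steps), then coupling, then global deprotection.

Assumption: the C8–C8'' axis is not defined in the target SMILES, so the (2S) product is accepted as the mixture of atropisomers; (2S)-naringenin is bought as the single enantiomer and its ee is confirmed by chiral HPLC.

**Route**

Step 1
Reactants: 1 apigenin
Product: 2 4',5,7-tri-O-benzylapigenin
Conditions: BnBr (4.5 equiv), K2CO3 (5 equiv), Bu4NI (cat.), DMF, 80 °C, 16 h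
Reagents that add atoms: benzyl bromide, BrCc1ccccc1
Why: Williamson ether synthesis (SN2); the chelated 5-OH is alkylated only under these forcing conditions, and the fully capped ring A is what later directs substitution to C8.

Step 2
Reactants: 2 4',5,7-tri-O-benzylapigenin
Product: 3 8-iodo-4',5,7-tri-O-benzylapigenin
Conditions: NIS (1.1 equiv), TFA (0.3 equiv), MeCN–CH2Cl2, 0 °C to rt
Reagents that add atoms: N-iodosuccinimide, O=C1CCC(=O)N1I
Why: Electrophilic aromatic iodination; in 5,7-dialkoxyflavones C8 (between O7 and the tied-back ring oxygen) reacts in preference to C6 (between two freely rotating benzyloxy groups), and ring B is deactivated by conjugation with the pyrone carbonyl.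

Step 3
Reactants: 3 8-iodo-4',5,7-tri-O-benzylapigenin
Product: 4 8-(tributylstannyl)-4',5,7-tri-O-benzylapigenin
Conditions: (Bu3Sn)2 (1.5 equiv), Pd(PPh3)4 (10 mol %), toluene, 110 °C, 16 h
Reagents that add atoms: hexabutylditin, CCCC[Sn](CCCC)(CCCC)[Sn](CCCC)(CCCC)CCCC
Why: Pd-catalysed stannylation of an aryl iodide with a distannane (oxidative addition to zerovalent palladium, Sn–Sn transmetalation, reductive elimination); the arylstannane is the standard precursor for tin–lead exchange.

Step 4
Reactants: 5 (2S)-naringenin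
Product: 6 (2S)-naringenin 4',5,7-triacetate
Conditions: Ac2O (5 equiv), pyridine, 0 °C to rt, 4 h
Reagents that add atoms: acetic anhydride, CC(=O)OC(C)=O
Why: O-acetylation by nucleophilic acyl substitution; fast capping of the 4'-OH shuts the quinone-methide ring-opening pathway, so C2 stays S.

Step 5
Reactants: 6 (2S)-naringenin 4',5,7-triacetate
Product: 7 (2S)-naringenin 4',5-diacetate (7-OH free)
Conditions: PhSH (1.05 equiv), imidazole (0.2 equiv), NMP, 0 °C, 3 h
Reagents that add atoms: none
Why: Chemoselective thiolate-mediated deacylation (acyl transfer to sulfur); the 7-acetate is the ester of the most acidic phenol (para to C4=O) and leaves first, the 5-acetate is hindered and the 4'-acetate unactivated; C2 is not involved.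

Step 6
Reactants: 4 8-(tributylstannyl)-4',5,7-tri-O-benzylapigenin; 7 (2S)-naringenin 4',5-diacetate
Product: 9 (2S)-4',5-di-O-acetyl-8-[4',5,7-tris(benzyloxy)flavon-8-yl]naringenin (C8–C8'' atropisomer mixture), via flavon-8-yllead triacetate 8 (not isolated)
Conditions: 4 (1.3 equiv), Pb(OAc)4 (1.2 equiv), Hg(OCOCF3)2 (5 mol %), CHCl3, 40 °C, dark, 4 h; then 7 (1.0 equiv), pyridine (4 equiv), CHCl3, 50 °C, 16 h
Reagents that add atoms: none
Why: Proposed new method: a Pinhey ortho-arylation of a phenol by an aryllead triacetate, used here to join two complete flavonoids — tin–lead exchange turns the innately nucleophilic flavone C8 into the aryl cation equivalent 8 (the stannane is kept in excess so no free Pb(OAc)4 can acetoxylate the flavanone), the acidic 7-OH of 7 displaces acetate on tetravalent lead, and ligand coupling in the aryloxy(aryl)lead diacetate delivers the aryl group to the ortho carbon through a cyclohexa-2,4-dienone that tautomerises to the phenol while lead leaves as divalent lead; C8 is expected over C6 because, with the 5-OH unchelated, a 7-hydroxychromanone transfers ortho groups to C8 as in Claisen and Fries shifts of 7-hydroxybenzopyranones, and C6 is flanked by the 5-acetoxy group; the closest known reactions are arylations of 3,5-disubstituted phenols and 4-hydroxycoumarins with 2,4,6-trimethoxyphenyllead triacetate, which give tetra-ortho-substituted biaryls; C2 (S) is a spectator and the new axis forms without control.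

Step 7
Reactants: 9 (2S)-4',5-di-O-acetyl-8-[4',5,7-tris(benzyloxy)flavon-8-yl]naringenin
Product: 11 (2S)-2,3-dihydrocupressuflavone (target), via debenzylated 4',5-diacetate 10 (not isolated)
Conditions: H2 (1 atm), 10% Pd/C, THF–MeOH (1:1), rt, 6 h; filter; then HCl (0.5 M in MeOH), 35 °C, 6 h
Reagents that add atoms: none
Why: Hydrogenolysis of the three benzyl ethers followed by acid-catalysed transesterification of the two aryl acetates; neutral and then mildly acidic conditions keep the flavanone ring closed, so C2 stays S, and the flavone C2=C3 bond and both carbonyls are inert at 1 atm and rt.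

**Compound list**

1 | apigenin | O=c1cc(-c2ccc(O)cc2)oc2cc(O)cc(O)c12 | starting material
2 | 4',5,7-tri-O-benzylapigenin | O=c1cc(-c2ccc(OCc3ccccc3)cc2)oc2cc(OCc3ccccc3)cc(OCc3ccccc3)c12 | intermediate
3 | 8-iodo-4',5,7-tri-O-benzylapigenin | O=c1cc(-c2ccc(OCc3ccccc3)cc2)oc2c(I)c(OCc3ccccc3)cc(OCc3ccccc3)c12 | intermediate
4 | 8-(tributylstannyl)-4',5,7-tri-O-benzylapigenin | CCCC[Sn](CCCC)(CCCC)c1c(OCc2ccccc2)cc(OCc2ccccc2)c2c(=O)cc(-c3ccc(OCc4ccccc4)cc3)oc12 | intermediate
5 | (2S)-naringenin | O=C1C[C@@H](c2ccc(O)cc2)Oc2cc(O)cc(O)c12 | starting material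
6 | (2S)-naringenin 4',5,7-triacetate | O=C1C[C@@H](c2ccc(OC(C)=O)cc2)Oc2cc(OC(C)=O)cc(OC(C)=O)c12 | intermediate
7 | (2S)-naringenin 4',5-diacetate (7-OH free) | O=C1C[C@@H](c2ccc(OC(C)=O)cc2)Oc2cc(O)cc(OC(C)=O)c12 | intermediate
8 | [4',5,7-tris(benzyloxy)flavon-8-yl]lead triacetate | CC(=O)O[Pb](OC(C)=O)(OC(C)=O)c1c(OCc2ccccc2)cc(OCc2ccccc2)c2c(=O)cc(-c3ccc(OCc4ccccc4)cc3)oc12 | intermediate
9 | (2S)-4',5-di-O-acetyl-8-[4',5,7-tris(benzyloxy)flavon-8-yl]naringenin | O=C1C[C@@H](c2ccc(OC(C)=O)cc2)Oc2c1c(OC(C)=O)cc(O)c2-c1c(OCc2ccccc2)cc(OCc2ccccc2)c2c(=O)cc(-c3ccc(OCc4ccccc4)cc3)oc12 | intermediate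
10 | (2S)-2,3-dihydrocupressuflavone 4',5-diacetate (flavanone unit) | O=C1C[C@@H](c2ccc(OC(C)=O)cc2)Oc2c1c(OC(C)=O)cc(O)c2-c1c(O)cc(O)c2c(=O)cc(-c3ccc(O)cc3)oc12 | intermediate
11 | (2S)-5,7-dihydroxy-8-[5,7-dihydroxy-2-(4-hydroxyphenyl)-4-oxo-4H-chromen-8-yl]-2-(4-hydroxyphenyl)chroman-4-one | O=C1C[C@@H](c2ccc(O)cc2)Oc2c1c(O)cc(O)c2-c1c(O)cc(O)c2c(=O)cc(-c3ccc(O)cc3)oc12 | target

**Count**
Total steps: 7. Longest linear sequence: 5 steps (steps 1, 2, 3, 6, 7).

**Steps most likely to fail, with fallbacks**

Step 6. The ligand coupling may be slow on the para-acyl phenol 7, or may give C6/C8 mixtures. The fallback makes the biaryl bond on an achiral benzopyranone and creates C2 afterwards. It sets out from stannane 4: 8 is generated as in step 6 and used to arylate commercial 5,7-dihydroxychromone (pyridine, CHCl3, 50 °C), where benzopyranone bond fixation sends the transfer from O7 to C8, giving 5,7-dihydroxy-8-[4',5,7-tris(benzyloxy)flavon-8-yl]chromone F1. Asymmetric conjugate addition of 4-hydroxyphenylboronic acid to the chromone C2=C3 bond of F1 (Pd(OCOCF3)2, the t-BuPyOx enantiomer that gives the 2S product, NH4PF6, H2O, ClCH2CH2Cl, 60 °C) then gives (2S)-8-[4',5,7-tris(benzyloxy)flavon-8-yl]naringenin F2; the flavone half is β,β-disubstituted and does not react. Hydrogenolysis of F2 (H2, Pd/C, THF–MeOH) comes back to the route at 11.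

Step 3. The di-ortho-alkoxy aryl iodide is hindered, so transmetalation may be slow and homocoupling or protodeiodination may take over. The fallback avoids halide and tin by direct electrophilic plumbation. It sets out from 2: Pb(OAc)4 in CHCl3–AcOH (Cl2CHCO2H as promoter if needed, followed by exchange with AcOH), as practised for 1,3,5-trimethoxybenzene, metalates C8–H directly and comes back to the route at 8, which is then isolated by precipitation. This fallback makes no new compound (F0).

Step 5. Over-deacetylation or loss of the labile 5-acetate is possible. The fallback masks O7 first instead of unmasking it last. It sets out from 5: TBSCl (1.05 equiv), imidazole, DMF, 0 °C silylates the most acidic 7-OH to give (2S)-7-O-(tert-butyldimethylsilyl)naringenin F3. Ac2O in pyridine gives (2S)-7-O-(tert-butyldimethylsilyl)naringenin 4',5-diacetate F4, and HF·pyridine in THF at 0 °C removes the silyl group and comes back to the route at 7.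

**Further compounds**

F1 | step 6 | 5,7-dihydroxy-8-[4',5,7-tris(benzyloxy)flavon-8-yl]chromone | O=c1ccoc2c1c(O)cc(O)c2-c1c(OCc2ccccc2)cc(OCc2ccccc2)c2c(=O)cc(-c3ccc(OCc4ccccc4)cc3)oc12
F2 | step 6 | (2S)-8-[4',5,7-tris(benzyloxy)flavon-8-yl]naringenin | O=C1C[C@@H](c2ccc(O)cc2)Oc2c1c(O)cc(O)c2-c1c(OCc2ccccc2)cc(OCc2ccccc2)c2c(=O)cc(-c3ccc(OCc4ccccc4)cc3)oc12
F0 | step 3 | none | none
F3 | step 5 | (2S)-7-O-(tert-butyldimethylsilyl)naringenin | O=C1C[C@@H](c2ccc(O)cc2)Oc2cc(O[Si](C)(C)C(C)(C)C)cc(O)c12
F4 | step 5 | (2S)-7-O-(tert-butyldimethylsilyl)naringenin 4',5-diacetate | O=C1C[C@@H](c2ccc(OC(C)=O)cc2)Oc2cc(O[Si](C)(C)C(C)(C)C)cc(OC(C)=O)c12
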